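**Bench note.** 44% of the solid substrate read as tetra adduct at the last reading of Wednesday's run, against 41% at 2.00 min, a rise of the order of the scatter. Across the last readings of the runs, tetra adduct climbs with the partner charge, while single product reads near 10% in each. Leave the partner charges as weighed.

all flasks: solid substrate 0.0020 M
- Saturday's: partner 1.2 mM; run made earlier
- Friday's: partner 3 mM; run made earlier
- Wednesday's: partner 3.9 mM; run made earlier
- south: partner 5.00 mM; time 10 min
- north: partner 1.60 mM; time 10 min
- south-west: partner 2.40 mM; time 10 min

| run | time / min | single product / % | tetra adduct / % |
|---|---|---|---|
| Saturday's | 0.833 | 5 | 12 |
| Saturday's | 2.50 | 10 | 5 |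
| Saturday's | 5.00 | 9 | 7 |
| Saturday's | 8.00 | 11 | 11 |
| Friday's | 2.00 | 13 | 33 |
| Friday's | 4.00 | 9 | 28 |
| Friday's | 5.00 | 10 | 33 |
| Friday's | 8.00 | 10 | 31 |
| Wednesday's | 2.00 | 11 | 41 |
| Wednesday's | 4.00 | 11 | 41 |
| Wednesday's | 5.00 | 10 | 45 |
| Wednesday's | 8.00 | 11 | 44 |

(each reading ± 2 percentage points)

- solid substrate is a solid; its amount is given per volume of the solution
- at the start none of the solid substrate is in solution

- which of these holds the largest part of the solid substrate at the end of south (solid substrate / double product / triple product / tetra adduct / single product)
- which of these holds the largest part of the solid substrate at the end of north (solid substrate / double product / triple product / tetra adduct / single product)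
- which of these holds the largest part of the solid substrate at the end of south-west (solid substrate / double product / triple product / tetra adduct / single product)
- final single product in south-west, as a percentage of the solid substrate charged

**Partner overhead.** Partner is treated here as the limiting reagent, at 4 per tetra adduct. A first round counts single product as the other partner sink, 0.220 mM. Put back into Wednesday's run, this gives 46.0% tetra adduct, more than the reading of 44%. A second round therefore reads from the last readings of the three runs the partner charged that does not end in tetra adduct, the partner overhead, 0.407 mM. Tetra adduct is then the charge less the overhead, over 4 times the solid substrate: 24.9% in south-west. This reckoning sets no figure for the solid.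

**The forecast.** It names tetra adduct for south, solid substrate for north, solid substrate for south-west and 10.4% single product, holding that “undissolved solid buffers the solution”. For south-west it gives tetra adduct about 24%, a little below the reckoning above, and solid about 60%.

**The result.** South and south-west end with tetra adduct the largest of the forms asked, north with solid substrate, and south-west holds 10.2% single product. South-west has 23.5% tetra adduct, 15.5% solid substrate and 41.0% dissolved starting material.

    solid substrate ⇌ starting material, rate k1*(cs1 - [starting material]) while solid is left; crystals form when [starting material] > cs1 (solubility = 0.820 mM, k = 0.350 s⁻¹)
    partner + double product → triple product + by-product (k = 7100 M⁻¹ s⁻¹)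
    partner + triple product → tetra adduct + by-product (k = 4000 M⁻¹ s⁻¹)
    partner + single product → double product + by-product (k = 2300 M⁻¹ s⁻¹)
    starting material + triple product → side product (k = 220 M⁻¹ s⁻¹)
    starting material + partner → single product + by-product (k = 4000 M⁻¹ s⁻¹)

**Overhead reused.** The overhead gave 24.9% against 23.5% in south-west, and it gives 14.9% against 13.5% in north. In south-west, half of the turnover of starting material with partner up to the asked time is done by 1.65 s, far sooner than the 10 min allowed, and tetra adduct there stands at 23.5% at 5.00 min and 23.5% at 10.0 min.

(The data come from a simulation with made-up constants, noise included.)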